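The cyclohexene ring (p-menthane numbering) is cut at two ring bonds: C3–C4, joining the allylic CH2 to the oxygen-bearing quaternary carbon C4, and the C1=C2 alkene. The key step exploits the homoallylic array C4(O)–C3H2–C2H=C1(CH3) of the six-membered ring: catalytic asymmetric allylboration of an acyclic dienone forms C3–C4 and the only stereocentre, and ring-closing metathesis in the same flask closes the carbocycle through C1=C2. The precursor, 2,6-dimethylhepta-1,6-dien-3-one, carries the isopropyl group as isopropenyl so that the chiral catalyst tells an sp2 from an sp3 ketone substituent; it is hydrogenated afterwards. O-Acylation with a dibromoanisoyl chloride and a twofold Stille prenylation finish the ester.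

Key step: step 2

Remark 1: 5 is taken as a catalogue reagent; failing that, it is made in one operation from triisopropyl borate and allylmagnesium bromide.
Remark 2: the (R)-binaphthol is assumed to direct allyl to the Re face of the carbonyl of 4 (priority O > isopropenyl > CH2), which gives the (R)-carbinol; if the sense of induction proves opposite, the (S)-antipode is used.

Step 1
Reactants: 1 4-bromo-2-methylbut-1-ene; 2 N-methoxy-N-methylmethacrylamide
Product: 4 2,6-dimethylhepta-1,6-dien-3-one, via homoallyl Grignard reagent 3 (not isolated)
Conditions: 1, Mg, THF, 40 °C; then 2, THF, −78 to 0 °C; quench into cold aq. HCl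
Reagents that add atoms: none
Why: Weinreb ketone synthesis: the homoallyl Grignard reagent adds once to the N-methoxy-N-methylamide and the magnesium chelate collapses to the isopropenyl ketone only on the acidic quench, which also protonates the liberated N,O-dimethylhydroxylamine before it can add to the enone.

Step 2
Reactants: 4 2,6-dimethylhepta-1,6-dien-3-one; 5 diisopropyl allylboronate (1.5 equiv)
Product: 8 (1R)-4-methyl-1-(prop-1-en-2-yl)cyclohex-3-en-1-ol, via triene borate 6 (not isolated), via cyclic borate 7 (not isolated)
Conditions: (R)-3,3'-dibromo-1,1'-bi-2-naphthol (15 mol %), PhCF3–toluene, −35 °C; then RuCl2(=CHPh)(H2IMes)(PCy3) (second-generation Grubbs catalyst, 5 mol %), same flask, 40 °C; aq. NaHCO3 work-up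
Reagents that add atoms: none
Why: Exchange of one isopropoxide of 5 for the binaphthol gives a chiral, more Lewis-acidic allylboronate that transfers allyl to the ketone carbon of 4 through a closed six-membered chair transition state (C3–C4 bond; chiral-diol-catalysed asymmetric allylboration of ketones), and the ruthenium alkylidene then loads on the new terminal allyl alkene of 6 and closes onto the 1,1-disubstituted chain alkene through a ruthenacyclobutane with loss of ethene (C1=C2 bond; ring-closing olefin metathesis, with no work-up between the two catalytic events). The six-membered carbocycle is thus closed at its alkene, by metathesis of two pendant alkene termini, not at a single bond. The only stereocentre, C4, is set in the allylboration by the binaphthol on boron, which should place the planar isopropenyl group pseudo-equatorial and the CH2 chain pseudo-axial so that allyl adds to the Re face of the carbonyl; metathesis does not touch C4. The step needs 1,2- over 1,4-addition (inherent to the cyclic boron transition state), enantioface selection (secured by the sp2/sp3 contrast of the two ketone substituents, the reason isopropyl is carried as isopropenyl) and a single mode of ring closure (secured because the isopropenyl group could only close a four-membered ring with the allyl group or a tetrasubstituted cyclopentene with the chain alkene).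

Step 3
Reactants: 8 (1R)-4-methyl-1-(prop-1-en-2-yl)cyclohex-3-en-1-ol
Product: 9 (1R)-4-methyl-1-(propan-2-yl)cyclohex-3-en-1-ol [(R)-terpinen-4-ol]
Conditions: H2 (1 atm), RhCl(PPh3)3 (5 mol %), benzene–EtOH, 25 °C
Reagents that add atoms: none
Why: Homogeneous hydrogenation on monovalent rhodium is very sensitive to alkene substitution, so the 1,1-disubstituted isopropenyl group should be saturated well before the trisubstituted ring alkene, a chemoselection familiar from isopropenyl-bearing p-menthadienes; neutral conditions leave the tertiary alcohol and C4 untouched.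

Step 4
Reactants: 9 (R)-terpinen-4-ol; 10 3,5-dibromo-4-methoxybenzoic acid
Product: 12 (1R)-4-methyl-1-(propan-2-yl)cyclohex-3-en-1-yl 3,5-dibromo-4-methoxybenzoate, via acid chloride 11 (not isolated)
Conditions: 10, (COCl)2, cat. DMF, CH2Cl2, 0 °C to rt, then evaporation; separately 9, n-BuLi, THF, −78 °C; then 11 in THF, −78 °C to rt
Reagents that add atoms: none
Why: Acylation of a preformed lithium alkoxide by an aroyl chloride (addition–elimination at the acyl carbon) is the standard answer to a hindered tertiary alcohol; all butyllithium is consumed by the O–H before the aryl bromide is added, and no bond to C4 is broken, so the configuration is retained.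

Step 5
Reactants: 12 (R)-terpinen-4-yl 3,5-dibromo-4-methoxybenzoate; 13 tributyl(3-methylbut-2-en-1-yl)stannane (2.5 equiv)
Product: 14 (1R)-4-methyl-1-(propan-2-yl)cyclohex-3-en-1-yl 4-methoxy-3,5-bis(3-methylbut-2-en-1-yl)benzoate
Conditions: Pd(PPh3)4 (10 mol %), DMF, 90 °C
Reagents that add atoms: none
Why: Twofold Stille coupling: zerovalent palladium inserts into each aryl–Br bond, the prenyl group is transferred from tin and reductive elimination at its unsubstituted CH2 terminus should give the linear 3-methylbut-2-enyl groups, while the tertiary homoallylic ester cannot ionise to a π-allyl complex and C4 stays untouched.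

Compound list
1 | 4-bromo-2-methylbut-1-ene | C=C(C)CCBr | starting material
2 | N-methoxy-N,2-dimethylprop-2-enamide (N-methoxy-N-methylmethacrylamide) | C=C(C)C(=O)N(C)OC | starting material
3 | (3-methylbut-3-en-1-yl)magnesium bromide | C=C(C)CC[Mg]Br | intermediate
4 | 2,6-dimethylhepta-1,6-dien-3-one | C=C(C)C(=O)CCC(C)=C | intermediate
5 | dipropan-2-yl prop-2-en-1-ylboronate (diisopropyl allylboronate) | C=CCB(OC(C)C)OC(C)C | starting material
6 | (4R)-7-methyl-4-(prop-1-en-2-yl)octa-1,7-dien-4-yl dipropan-2-yl borate | CC(C)OB(OC(C)C)O[C@@](CCC(C)=C)(C(C)=C)CC=C | intermediate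
7 | (1R)-4-methyl-1-(prop-1-en-2-yl)cyclohex-3-en-1-yl dipropan-2-yl borate | CC(C)OB(OC(C)C)O[C@@]1(C(C)=C)CC=C(C)CC1 | intermediate
8 | (1R)-4-methyl-1-(prop-1-en-2-yl)cyclohex-3-en-1-ol | O[C@@]1(C(C)=C)CC=C(C)CC1 | intermediate
9 | (1R)-4-methyl-1-(propan-2-yl)cyclohex-3-en-1-ol | O[C@@]1(C(C)C)CC=C(C)CC1 | intermediate
10 | 3,5-dibromo-4-methoxybenzoic acid | COc1c(Br)cc(C(=O)O)cc1Br | starting material
11 | 3,5-dibromo-4-methoxybenzoyl chloride | COc1c(Br)cc(C(=O)Cl)cc1Br | intermediate
12 | (1R)-4-methyl-1-(propan-2-yl)cyclohex-3-en-1-yl 3,5-dibromo-4-methoxybenzoate | COc1c(Br)cc(C(=O)O[C@@]2(C(C)C)CC=C(C)CC2)cc1Br | intermediate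
13 | tributyl(3-methylbut-2-en-1-yl)stannane | CCCC[Sn](CCCC)(CCCC)CC=C(C)C | starting material
14 | (1R)-4-methyl-1-(propan-2-yl)cyclohex-3-en-1-yl 4-methoxy-3,5-bis(3-methylbut-2-en-1-yl)benzoate | COc1c(CC=C(C)C)cc(C(=O)O[C@@]2(C(C)C)CC=C(C)CC2)cc1CC=C(C)C | target

Total step count: 5. Longest linear sequence: 5 steps (1/2 → 4 → 8 → 9 → 12 → 14).

Steps most likely to fail

Step 2. The allyl transfer may discriminate the two carbonyl faces insufficiently, or boron and binaphthol residues may stall the ruthenium carbene before ring closure is complete. Fallback: the two bond formations are decoupled and the allyl transfer is moved from a closed boron transition state to an open, Lewis-acid-mediated one. Setting out from 4, addition of tetraallylstannane (C=CC[Sn](CC=C)(CC=C)CC=C) under Ti(OiPr)4/1,1'-bi-2-naphthol/propan-2-ol catalysis should give the free triene alcohol (4R)-7-methyl-4-(prop-1-en-2-yl)octa-1,7-dien-4-ol F1. This is isolated, brought to enantiopurity if necessary by preparative chromatography on a chiral stationary phase, and ring-closed in a separate operation with RuCl2(=CHPh)(H2IMes)(PCy3) in CH2Cl2 at 40 °C, which returns to the route at 8.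

Step 5. Allylic transposition during the prenyl transfer may give 1,1-dimethylallyl isomers, the second coupling may stay unfinished, or protodebromination may intervene, all on the most valuable intermediate. Fallback: prenylation is moved ahead of the esterification and done by a linear-selective Negishi coupling. Setting out from 10, methylation (MeI, K2CO3, DMF) gives methyl 3,5-dibromo-4-methoxybenzoate F2. Coupling with 3-methylbut-2-enylzinc bromide (CC(C)=CC[Zn]Br; Pd(OAc)2, a dialkylbiarylphosphine ligand, THF, rt) gives methyl 4-methoxy-3,5-bis(3-methylbut-2-en-1-yl)benzoate F3. Hydrolysis (LiOH, THF–H2O) gives 4-methoxy-3,5-bis(3-methylbut-2-en-1-yl)benzoic acid F4. 1-Chloro-N,N,2-trimethylprop-1-en-1-amine (CC(C)=C(Cl)N(C)C) converts it, under neutral conditions that spare the prenyl alkenes, into 4-methoxy-3,5-bis(3-methylbut-2-en-1-yl)benzoyl chloride F5. Acylation of the lithium alkoxide of 9 with F5 as in step 4 then gives 14 directly.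

Step 3. Hydrogenation may run on to the ring alkene or shift it, or be sluggish at the hindered isopropenyl group next to the quaternary carbon. Fallback: the reduction is avoided by carrying isopropyl from the start. The kinetic enolate of 3-methylbutan-2-one (CC(C)C(C)=O; LiN(iPr)2, THF, −78 °C) is alkylated with 3-bromo-2-methylprop-1-ene (C=C(C)CBr) to give 2,6-dimethylhept-6-en-3-one F6. With 5 and the dibromobinaphthol of whichever sense delivers the (R)-carbinol from F6, otherwise under the conditions of step 2, this should give, via (4R)-7-methyl-4-(propan-2-yl)octa-1,7-dien-4-yl dipropan-2-yl borate F7 and (1R)-4-methyl-1-(propan-2-yl)cyclohex-3-en-1-yl dipropan-2-yl borate F8, the alcohol 9 directly. The price is a weaker contrast between the two ketone substituents (isopropyl against a primary alkyl chain), so the enantiomeric purity of 9 would have to be secured by preparative chromatography on a chiral phase. This fallback sets out from 5 and rejoins the route at 9.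

Further compounds
F1 | step 2 | (4R)-7-methyl-4-(prop-1-en-2-yl)octa-1,7-dien-4-ol | O[C@@](CCC(C)=C)(C(C)=C)CC=C
F2 | step 5 | methyl 3,5-dibromo-4-methoxybenzoate | COC(=O)c1cc(Br)c(OC)c(Br)c1
F3 | step 5 | methyl 4-methoxy-3,5-bis(3-methylbut-2-en-1-yl)benzoate | COC(=O)c1cc(CC=C(C)C)c(OC)c(CC=C(C)C)c1
F4 | step 5 | 4-methoxy-3,5-bis(3-methylbut-2-en-1-yl)benzoic acid | COc1c(CC=C(C)C)cc(C(=O)O)cc1CC=C(C)C
F5 | step 5 | 4-methoxy-3,5-bis(3-methylbut-2-en-1-yl)benzoyl chloride | COc1c(CC=C(C)C)cc(C(=O)Cl)cc1CC=C(C)C
F6 | step 3 | 2,6-dimethylhept-6-en-3-one | CC(C)C(=O)CCC(C)=C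
F7 | step 3 | (4R)-7-methyl-4-(propan-2-yl)octa-1,7-dien-4-yl dipropan-2-yl borate | CC(C)OB(OC(C)C)O[C@@](CCC(C)=C)(C(C)C)CC=C
F8 | step 3 | (1R)-4-methyl-1-(propan-2-yl)cyclohex-3-en-1-yl dipropan-2-yl borate | CC(C)OB(OC(C)C)O[C@@]1(C(C)C)CC=C(C)CC1
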